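The slowness of the late beta run was what I looked at first. These flasks and questions stood before me:

| flask | starting material | reagent | free catalyst | target | time |
|---|---|---|---|---|---|
| beta | 100 mM | 100 mM | 0.200 mM |  |  |
| eta | 50.0 mM | 50.0 mM | 0.200 mM |  |  |
| zeta | 100 mM | 100 mM | 0.200 mM | 30.0 mM |  |
| delta | 100 mM | 100 mM | 0.300 mM |  |  |
| epsilon | 20.0 mM | 100 mM | 0.200 mM |  | 10 h |

| run | time / h | [starting material] / mM |
|---|---|---|
| beta run | 0.40 | 92.1 |
| beta run | 0.68 | 87.4 |
| beta run | 1.2 | 79.7 |
| beta run | 2.0 | 70.2 |
| beta run | 3.4 | 59.0 |
| beta run | 5.8 | 46.3 |
| beta run | 10 | 34.3 |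
| eta run | 0.40 | 45.4 |
| eta run | 0.68 | 43.4 |
| eta run | 1.2 | 39.8 |
| eta run | 2.0 | 35.4 |
| eta run | 3.4 | 29.1 |
| eta run | 5.8 | 23.8 |
| eta run | 10 | 17.1 |
| zeta run | 0.40 | 92.3 |
| zeta run | 0.68 | 87.0 |
| zeta run | 1.2 | 79.4 |
| zeta run | 2.0 | 70.5 |
| zeta run | 3.4 | 59.4 |
| zeta run | 5.8 | 47.5 |
| zeta run | 10 | 34.4 |
| delta run | 0.40 | 89.2 |
| delta run | 0.68 | 83.7 |
| delta run | 1.2 | 73.9 |
| delta run | 2.0 | 63.0 |
| delta run | 3.4 | 50.0 |
| delta run | 5.8 | 38.0 |
| delta run | 10 | 27.0 |

(scatter of a reading: 0.3 mM)

- Overall: starting material + reagent -> target, with free catalyst as catalyst.
- Constant volume, constant temperature.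
- A reading of a species includes what of it is bound.
- "The second partner" is reagent.
- An order is taken over about fifteen percent of the charge, up and down.

1. how the opening rate goes with [free catalyst] round the charge of the beta run: the exponent of the rate at two percent of starting material gone to target
2. starting material in the epsilon run at 10 h, as a share of the starting material charged

The bench rule for a falling signal is one exponential with the opening time constant. In the beta run c(starting material) fell from 100 mM to 92.1 mM in 0.40 h, so that constant was 4.86 h. At 10 h the rule left 12.8 mM, but the reading was 34.3 mM.

The border showed in the last stretch of the beta run, from 5.8 h to 10 h. The time for c(starting material) to fall by a factor e there, which I call the tail time constant, read 14.0 h, which is 2.88 times the opening one. The delta run, with 1.50 times the free catalyst, read 12.3 h on the same stretch.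

So I reckoned with two clocks in parallel, a tail rate constant of 0.0714 /h and a catalysed part, which is the opening rate constant minus the tail one. That part read 0.134 /h in the beta run, larger than the tail, and 0.214 /h in the delta run. This gave me an order of 1.15, with the scatter of the first readings on it; the unsubtracted slopes give 0.810.

For the epsilon run, the beta run had fallen by 1.07 time constants at 10 h, of which the tail accounts for 0.714, leaving 0.356 catalysed. The beta and eta runs, each taken as a share of its charge, read as nearly one curve, and their ratio of reagent to starting material is the same, so I took the catalysed fall to go with that ratio, as a guess. In the epsilon run starting material is the limiting reagent, with 20.0 mM less than the 100 mM of reagent, and that ratio is 5.00. Scaling the catalysed part by it left me 8.27%.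

The forecast differed from me on both counts. It gave 0.8 (0.65 to 0.95) and 15% (1% to 36%), saying: “So val is poorly determined, and I take the middle.”

The flask gave an order of 1.1 and, in the epsilon run, 4.78%, below my figure.

    free catalyst + starting material → catalyst-substrate complex (1915 /M/h)
    catalyst-substrate complex + reagent → loaded catalyst (1606 /M/h)
    loaded catalyst → target + free catalyst (878.4 /h)
    starting material → decomposed substrate (0.05796 /h)
    catalyst-substrate complex → spent catalyst + starting material (0.7560 /h)

Starting material went to decomposed substrate throughout, with a time constant of 17.3 h, while catalyst-substrate complex went to spent catalyst and starting material with one of 1.32 h. Reckoned with the tail time constant, the catalysed fall in the epsilon run at 10 h was 6.54 times that of the beta run, and the tail made up a quarter of the whole fall there, against 54.6% in the delta run.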